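## The problem

The target is a nine-membered carbocycle, numbered here C1 (acetoxy carbon) to C9 (side-chain carbon). It holds an E trisubstituted alkene C3=C4 (a trans-cyclononene), a ring-cis alkene C6=C7 that carries the formyl carbon C18, and three adjacent ring stereocentres: C8 (formyl carbon C19), C9 and C1. A fourth stereocentre, the methine C10 with its methyl C20 and a homoprenyl chain (C11–C15), lies outside the ring and is conformationally mobile. End-to-end closure of such a ring is disfavoured by medium-ring strain and by the E alkene, so the ring is better derived from a larger ring that closes easily. Only C1 can be set reliably by a catalyst on an open chain. C9 must then follow from C1, C8 from C9 (trans), and C10 from C9 with help from the C1 oxygen. C8 is the one centre that can be corrected later, because it is α to a formyl group and allylic. The 1,4-dialdehyde with its enolisable C8–H, the doubly allylic C5 methylene, the acetate and the strained E alkene will not survive strong acid or base, so the aldehydes must appear last. The enabling feature is that C8 bears a carbon at the carboxyl level (C19) while its neighbour C9 bears C10 with the methyl C20. If C20 is oxidised and joined to C19 through oxygen, C19–C8 is an ester α-carbon pair and C9=C10–C20–O an allylic alcohol inside a thirteen-membered lactone (O, C19, C8, C7 to C1, C9, C10, C20), and a [3,3] shift forms C8–C9 and both stereocentres.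

## Retrosynthesis

**Aldehydes and acetate.** Target 36 is traced to diol 35, which comes from bis-silyl ether acetate 34 and that from alcohol 33. No skeletal bond is cut. Keeping C18 and C19 as silyl ethers until the last two steps protects C8, and the forward oxidation must convert both hydroxyls at once so that no hydroxy aldehyde can close to a lactol.

**C10–H.** Alcohol 33 is traced to methylene compound 32 by removing H2 across C10=C20. C10 cannot be carried through the key step as a stereocentre, because C10 is an sp2 carbon of the rearranging allyl unit. The free C1 hydroxyl, homoallylic to the methylene, is the handle that distinguishes the two faces. The C19 oxygen on the other flank is therefore silylated, and a cationic rhodium catalyst is preferred over an iridium one because three trisubstituted alkenes must stay.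

**Oxidation level at C19.** Compound 32 comes from acid 29 by reduction to alcohol 30, silylation to 31 and PMB removal. This is simpler than carrying an aldehyde at the epimerisable C8 through four steps.

**C8–C9 (key).** Acid 29 is cut at C8–C9 and the O–C20 bond is restored, giving the thirteen-membered lactone 26. Against direct nine-membered closures, this makes the ring by contraction of a macrocycle that closes readily and sets C8 and C9 in one pericyclic event. Lactone 26 has a single stereocentre (C1) and no medium ring. The forward reaction needs the E geometry of C9=C10 (C1 trans to C20), a ketene acetal with C7 cis to the silyloxy group, and bonding on the face of C9 opposite the C1 ether.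

**Ester bond C19–O–C20.** Lactone 26 is opened to hydroxy acid 25. Closing at the ester is preferred over any C–C macrocyclisation because three planar alkene units preorganise the chain. The alcohol, not the β,γ-unsaturated acid, is activated, so the acid cannot form a ketene or shift its alkene. Acid 25 comes from seco ester 23 through 24, which requires the C20 silyl ether (TBS) to be removable beside the C18 silyl ether (TBDPS).

**C4–C5 and C3–CH3.** Seco ester 23 is cut between the alkenyl carbon C4 and the allylic carbon C5, and the C3 methyl is removed, giving alkyne 12 and allylic chloride 21. Carboalumination fixes the E C3=C4 alkene and the palladium coupling joins the skipped diene without touching either alkene geometry. The two fragments are of similar size.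

**C1–C2.** Alkyne 12 comes from alcohol 11, which is cut into enal 8 and allenylboronate 9. This is the only step that needs an external chiral source, and a catalytic propargylation of an enal is well suited to it.

**C10–C11 and C7–C8.** Enal 8 (via alcohol 7) is cut to alkenyl iodide 4 and bromide 5. Chloride 21 (via hydroxy ester 20) is cut to alkenyl iodide 15 and bromoacetate 16. Both iodides come from mono-silylated but-2-yne-1,4-diol (2 and 13, from diol 1) by hydroxyl-directed trans-hydroalumination and iodination. This fixes both trisubstituted alkene geometries from one cheap alkyne.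

## Roads not taken

**Alternative 1:** The ring is cut at C5–C6 and derived from a five-membered ring in which C3 and C8 are bonded. The potassium alkoxide of that precursor undergoes an anionic alkynyl oxy-Cope shift (C5–C6 forms, C3–C8 breaks), and protonation of the allenolate gives dienone A1.
- Merits: the ring and the E C3=C4 alkene form together, driven by enolate formation. C1, C9 and C10 are set on a cyclopentane, and C10 can come from the chiral pool. This is better than the late hydrogenation of the chosen plan.
- Weak points: A1 lacks both formyl carbons and the C8 stereocentre. The C8 ketone must be homologated to CH–CHO and C7 formylated on a strained, base-sensitive dienone. The precursor needs a quaternary C3 beside a tertiary carbinol, and its configuration together with the chair or boat preference decides the alkene geometry.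
- Comparison: the chosen plan delivers the ring with C18 and C19 already on the right carbons and C8 set with C9. Against the advantage of A1 at C10 it offers a directed hydrogenation of a known type.

**Alternative 2:** The C3=C4 alkene and a C7 carbonyl are traced to the shared C3–C7 bond of a fused six–five bicycle. KOt-Bu deprotonates the angular C7 hydroxyl, and Grob fragmentation with loss of a C4 mesylate gives cyclononenone A2.
- Merits: the fragmentation is stereospecific, so the alkene geometry follows from the bicycle. C1, C8, C9 and C10 are all set on a rigid framework before the ring opens. In certainty of stereocontrol this is superior to the chosen plan, whose facial selectivity is untested.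
- Weak points: the bicyclic precursor carries six or more stereocentres, including an angular methyl and an angular carbinol, and is long to make. A2 is a β-silyloxy ketone with an enolisable C8, formed under strong base, so elimination and epimerisation threaten. C6=C7 and C18 must still be added through a regioselective enol triflate and carbonylation.
- Comparison: the chosen plan is shorter to its key intermediate and leaves only functional-group changes after the ring is made.

**Alternative 3:** The ring is cut at C1–C9. CrCl2 reduces a C19 allylic bromide in the open-chain precursor, and the γ carbon C9 of the allylchromium adds to the C1 aldehyde, giving homoallylic alcohol A3.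
- Merits: this is the most convergent road. One step closes the ring and creates C1 and C9, C10 is already present, and no macrolactone has to be made and contracted. If it worked it would be shorter than the chosen plan.
- Weak points: a nine-membered ring with an E alkene must close directly by C–C bond formation. Both absolute configurations rest on induction from C10 alone. The C8=C19 methylene, part of a cross-conjugated diene with C6=C7, must then be turned into C8(H)–CHO with control at C8 in the presence of three other alkenes.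
- Comparison: the chosen plan offers a ring formation that is a contraction of an easily closed ring and a C8 centre created together with C9.

Key step: step 15

Remark: locants C1–C20 are those defined above and are used for all intermediates. TBS = tert-butyldimethylsilyl, TBDPS = tert-butyldiphenylsilyl, PMB = 4-methoxybenzyl, TMS = trimethylsilyl, nbd = norbornadiene, dppb = 1,4-bis(diphenylphosphino)butane, dppf = 1,1'-bis(diphenylphosphino)ferrocene, TRIP = 3,3'-bis(2,4,6-triisopropylphenyl)-1,1'-binaphthyl-2,2'-diyl hydrogen phosphate.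

Remark: the R catalyst in step 5 is assumed to direct attack to the Re face of enal 8, as it does with aryl and cinnamyl aldehydes.

## Route

Step 1
Reactants: 1 but-2-yne-1,4-diol
Product: 2 4-(TBS-oxy)but-2-yn-1-ol
Conditions: NaH (1.0 equiv), THF, 0 °C; TBSCl (1.0 equiv), rt
Reagents that add atoms: tert-butyldimethylsilyl chloride, CC(C)(C)[Si](C)(C)Cl
Why: Monosilylation of a symmetric diol through its sparingly soluble monosodium alkoxide, which limits double silylation.

Step 2
Reactants: 2 4-(TBS-oxy)but-2-yn-1-ol
Product: 4 (2Z)-4-(TBS-oxy)-3-iodobut-2-en-1-ol, via sodium alkenylaluminate 3 (not isolated)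
Conditions: NaAlH2(OCH2CH2OCH3)2, THF, 0 °C; I2 (excess), −78 °C → 0 °C
Reagents that add atoms: iodine, II
Why: Hydroxyl-directed trans-hydroalumination puts hydride on C9 and aluminium on C10 in a five-membered aluminate, and iodinolysis with retention gives the Z iodide. The temperature is kept at or below 0 °C so that the alkenylaluminate does not expel silyloxide to form an allene.

Step 3
Reactants: 4 (2Z)-4-(TBS-oxy)-3-iodobut-2-en-1-ol; 5 5-bromo-2-methylpent-2-ene
Product: 7 (2E)-3-[(TBS-oxy)methyl]-7-methylocta-2,6-dien-1-ol, via homoprenylzinc bromide 6 (not isolated)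
Conditions: 5, Zn dust, LiCl, THF, 40 °C; then 4, PdCl2(dppf) (3 mol %), THF, rt → 40 °C
Reagents that add atoms: none
Why: Negishi sp3–sp2 coupling with retention at the alkenyl iodide, so C1 ends cis to the chain and trans to C20. The dppf ligand suppresses β-hydride elimination, and alkylzinc halides tolerate the free hydroxyl.

Step 4
Reactants: 7 (2E)-3-[(TBS-oxy)methyl]-7-methylocta-2,6-dien-1-ol
Product: 8 (2E)-3-[(TBS-oxy)methyl]-7-methylocta-2,6-dienal
Conditions: MnO2 (15 equiv), CH2Cl2, rt
Reagents that add atoms: none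
Why: Neutral MnO2 oxidation of a primary allylic alcohol, which does not isomerise the trisubstituted alkene.

Step 5
Reactants: 8 (2E)-3-[(TBS-oxy)methyl]-7-methylocta-2,6-dienal; 9 allenylboronic acid pinacol ester
Product: 11 (4R,5E)-6-[(TBS-oxy)methyl]-10-methylundeca-5,9-dien-1-yn-4-ol, via pinacol borate 10 (not isolated)
Conditions: 9 (1.5 equiv), (R)-TRIP (10 mol %), 4 Å sieves, toluene, −20 °C; aq. NaHCO3
Reagents that add atoms: none
Why: Chiral phosphoric acid-catalysed propargylboration: the allenylboronate adds through a closed six-membered transition state (SE2′), giving only the homopropargylic alcohol. The R catalyst should direct attack to the Re face and set C1 as R, to be confirmed by Mosher ester analysis.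

Step 6
Reactants: 11 (4R,5E)-6-[(TBS-oxy)methyl]-10-methylundeca-5,9-dien-1-yn-4-ol
Product: 12 (4R,5E)-6-[(TBS-oxy)methyl]-4-(PMB-oxy)-10-methylundeca-5,9-dien-1-yne
Conditions: NaH, 4-methoxybenzyl chloride, Bu4NI (cat.), DMF, 0 °C → rt
Reagents that add atoms: 4-methoxybenzyl chloride, COc1ccc(CCl)cc1
Why: Williamson etherification. The C1 alkoxide cannot reach the C20 silyl ether across the E alkene, so no silyl migration is expected.

Step 7
Reactants: 1 but-2-yne-1,4-diol
Product: 13 4-(TBDPS-oxy)but-2-yn-1-ol
Conditions: NaH (1.0 equiv), THF, 0 °C; TBDPSCl (1.0 equiv), rt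
Reagents that add atoms: tert-butyldiphenylsilyl chloride, CC(C)(C)[Si](Cl)(c1ccccc1)c1ccccc1
Why: Monosilylation as in step 1. The bulkier silyl group is chosen so that the C20 TBS ether can later be removed beside it.

Step 8
Reactants: 13 4-(TBDPS-oxy)but-2-yn-1-ol
Product: 15 (2Z)-4-(TBDPS-oxy)-3-iodobut-2-en-1-ol, via sodium alkenylaluminate 14 (not isolated)
Conditions: NaAlH2(OCH2CH2OCH3)2, THF, 0 °C; I2 (excess), −78 °C → 0 °C
Reagents that add atoms: iodine, II
Why: The same directed trans-hydroalumination and iodination as in step 2. It fixes C5 trans to C18 across the future C6=C7 alkene.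

Step 9
Reactants: 15 (2Z)-4-(TBDPS-oxy)-3-iodobut-2-en-1-ol; 16 methyl bromoacetate
Product: 20 methyl (3E)-3-[(TBDPS-oxy)methyl]-5-hydroxypent-3-enoate, via trimethylsilyl ether 17 (not isolated), via zinc ester enolate 18 (not isolated), via silylated coupling product 19 (not isolated)
Conditions: 15, Me3SiCl, Et3N, Et2O, 0 °C, filtered and concentrated; 16, Zn dust, THF, 40 °C; combined, Pd(PPh3)4 (5 mol %), THF, 45 °C; citric acid, MeOH–H2O, 0 °C
Reagents that add atoms: none
Why: Palladium-catalysed Negishi coupling of a Reformatsky reagent with an alkenyl iodide, with retention, installs C8–C19 as a β,γ-unsaturated ester. The transient TMS ether keeps a zinc alkoxide from lactonising onto the cis-disposed ester, and mild acid frees the C5 hydroxyl on work-up.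

Step 10
Reactants: 20 methyl (3E)-3-[(TBDPS-oxy)methyl]-5-hydroxypent-3-enoate
Product: 21 methyl (3E)-5-chloro-3-[(TBDPS-oxy)methyl]pent-3-enoate
Conditions: NCS, Me2S, CH2Cl2, −20 °C → 0 °C
Reagents that add atoms: N-chlorosuccinimide, ClN1C(=O)CCC1=O
Why: Corey–Kim chlorination (alkoxysulfonium ion, SN2 by chloride) converts the primary allylic alcohol without allylic transposition. Alcohol 20 is used at once because it can lactonise on standing.

Step 11
Reactants: 12 (4R,5E)-6-[(TBS-oxy)methyl]-4-(PMB-oxy)-10-methylundeca-5,9-dien-1-yne; 21 methyl (3E)-5-chloro-3-[(TBDPS-oxy)methyl]pent-3-enoate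
Product: 23 methyl (3E,6E,9R,10E)-11-[(TBS-oxy)methyl]-3-[(TBDPS-oxy)methyl]-9-(PMB-oxy)-7,15-dimethylhexadeca-3,6,10,14-tetraenoate, via alkenyldimethylalane 22 (not isolated)
Conditions: Me3Al (3 equiv), Cp2ZrCl2 (0.5 equiv), CH2Cl2, 0 °C → rt; then 21, Pd(PPh3)4 (5 mol %), THF, rt
Reagents that add atoms: trimethylaluminium, C[Al](C)C
Why: Zirconium-catalysed carboalumination adds methyl and aluminium syn, with methyl on the internal carbon C3, and so fixes the E C3=C4 alkene. The allylic chloride adds oxidatively to zerovalent palladium, and the alkenyl group is transferred to the less hindered C5 terminus with retention at both alkenes (Negishi alkenyl–allyl coupling).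

Step 12
Reactants: 23 methyl (3E,6E,9R,10E)-11-[(TBS-oxy)methyl]-3-[(TBDPS-oxy)methyl]-9-(PMB-oxy)-7,15-dimethylhexadeca-3,6,10,14-tetraenoate
Product: 24 methyl (3E,6E,9R,10E)-3-[(TBDPS-oxy)methyl]-11-(hydroxymethyl)-9-(PMB-oxy)-7,15-dimethylhexadeca-3,6,10,14-tetraenoate
Conditions: HF·pyridine, pyridine, THF, 0 °C
Reagents that add atoms: none
Why: Buffered fluoride cleaves the primary TBS ether much faster than the primary TBDPS ether. The PMB ether and the ester are inert.

Step 13
Reactants: 24 methyl (3E,6E,9R,10E)-3-[(TBDPS-oxy)methyl]-11-(hydroxymethyl)-9-(PMB-oxy)-7,15-dimethylhexadeca-3,6,10,14-tetraenoate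
Product: 25 (3E,6E,9R,10E)-3-[(TBDPS-oxy)methyl]-11-(hydroxymethyl)-9-(PMB-oxy)-7,15-dimethylhexadeca-3,6,10,14-tetraenoic acid
Conditions: LiOH (3 equiv), THF–MeOH–H2O, 0 °C → rt; 0.5 M HCl to pH 4, 0 °C
Reagents that add atoms: lithium hydroxide, [Li+].[OH-]
Why: Saponification of the methyl ester. The low temperature and the trisubstituted β,γ-alkene should keep the double bond from moving into conjugation.

Step 14
Reactants: 25 (3E,6E,9R,10E)-3-[(TBDPS-oxy)methyl]-11-(hydroxymethyl)-9-(PMB-oxy)-7,15-dimethylhexadeca-3,6,10,14-tetraenoic acid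
Product: 26 (4E,7E,10R,11E)-4-[(TBDPS-oxy)methyl]-10-(PMB-oxy)-8-methyl-12-(4-methylpent-3-en-1-yl)-1-oxacyclotrideca-4,7,11-trien-2-one
Conditions: PPh3, DIAD, toluene (0.002 M), slow addition of 25, 0 °C → rt
Reagents that add atoms: none
Why: Mitsunobu macrolactonisation: the C20 hydroxyl is activated as an oxyphosphonium ion and displaced by the C19 carboxylate at a primary allylic carbon. The β,γ-unsaturated acid is never activated and so cannot form a ketene or isomerise, and three planar alkene units preorganise the chain.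

Step 15
Reactants: 26 (4E,7E,10R,11E)-4-[(TBDPS-oxy)methyl]-10-(PMB-oxy)-8-methyl-12-(4-methylpent-3-en-1-yl)-1-oxacyclotrideca-4,7,11-trien-2-one
Product: 29 (1R,3E,6E,8R,9S)-7-[(TBDPS-oxy)methyl]-1-(PMB-oxy)-3-methyl-9-(6-methylhepta-1,5-dien-2-yl)cyclonona-3,6-diene-8-carboxylic acid, via silyl ketene acetal 27 (not isolated), via silyl ester 28 (not isolated)
Conditions: TBSCl (2 equiv), KN(SiMe3)2 (1.5 equiv), THF–toluene, −78 °C; then 60–80 °C; K2CO3, MeOH–H2O, rt; pH 4 buffer
Reagents that add atoms: none
Why: KN(SiMe3)2 removes the doubly activated C8–H (α to the lactone carbonyl and allylic to C6=C7) and TBSCl traps the dienolate on oxygen as ketene acetal 27; on warming, the six atoms C8=C19–O–C20–C10=C9 undergo a suprafacial [3,3] shift in which C8–C9 forms, O–C20 breaks and the C10=C20 methylene appears, and silyl ester 28 is hydrolysed on work-up. The closest known reaction type is the Ireland–Claisen ring contraction of macrocyclic allylic lactones to 2-alkenylcycloalkanecarboxylic acids. The nine-membered ring is closed by a transannular bond across the thirteen-membered lactone, the seven-atom tether C7 to C1 bridging the termini of a chair-like six-membered array, so the ring contracts by four atoms, needs no high dilution, and is paid for by the new carbonyl. C9 is set relative to C1: allylic 1,3-strain with the cis chain carbon C11 holds C1–H in the alkene plane, which leaves the PMB ether on one face and C2, which leads to C8, on the other, so bonding occurs anti to the ether and gives the 1,9-trans relation. C8 is set relative to C9 by the ketene acetal geometry: a conjugated dienolate should place C7 cis to the oxygen that is silylated, as arylacetate and 3-alkenoate enolates do, and a thirteen-membered ring is large enough to hold this ring-trans double bond without extra strain. With C1 trans to C20 from steps 2 and 3, both tether ends are then pseudo-equatorial on the chair and C19 and C10 come out trans. The step needs O-silylation over C-silylation and this ketene acetal geometry; the ring-cis isomer would pass through the cis-fused chair to the C8 epimer, which is the outcome to be checked first. The other three alkenes are spectators, and the temperature stays far below that of a Cope shift of the new 1,5-diene.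

Step 16
Reactants: 29 (1R,3E,6E,8R,9S)-7-[(TBDPS-oxy)methyl]-1-(PMB-oxy)-3-methyl-9-(6-methylhepta-1,5-dien-2-yl)cyclonona-3,6-diene-8-carboxylic acid
Product: 30 (1R,3E,6E,8R,9S)-8-(hydroxymethyl)-7-[(TBDPS-oxy)methyl]-1-(PMB-oxy)-3-methyl-9-(6-methylhepta-1,5-dien-2-yl)cyclonona-3,6-diene
Conditions: LiAlH4, Et2O, 0 °C → rt
Reagents that add atoms: none
Why: Hydride reduction of the carboxylic acid to the primary alcohol. The carboxylate does not enolise, so C8 is not epimerised.

Step 17
Reactants: 30 (1R,3E,6E,8R,9S)-8-(hydroxymethyl)-7-[(TBDPS-oxy)methyl]-1-(PMB-oxy)-3-methyl-9-(6-methylhepta-1,5-dien-2-yl)cyclonona-3,6-diene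
Product: 31 (1R,3E,6E,8R,9S)-8-[(TBS-oxy)methyl]-7-[(TBDPS-oxy)methyl]-1-(PMB-oxy)-3-methyl-9-(6-methylhepta-1,5-dien-2-yl)cyclonona-3,6-diene
Conditions: TBSCl, imidazole, DMF, rt
Reagents that add atoms: tert-butyldimethylsilyl chloride, CC(C)(C)[Si](C)(C)Cl
Why: Standard silylation. It masks the C19 hydroxyl so that only the C1 hydroxyl can bind the hydrogenation catalyst later.

Step 18
Reactants: 31 (1R,3E,6E,8R,9S)-8-[(TBS-oxy)methyl]-7-[(TBDPS-oxy)methyl]-1-(PMB-oxy)-3-methyl-9-(6-methylhepta-1,5-dien-2-yl)cyclonona-3,6-diene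
Product: 32 (1R,3E,6E,8R,9S)-7-[(TBDPS-oxy)methyl]-8-[(TBS-oxy)methyl]-3-methyl-9-(6-methylhepta-1,5-dien-2-yl)cyclonona-3,6-dien-1-ol
Conditions: DDQ, CH2Cl2–pH 7 buffer (10:1), 0 °C
Reagents that add atoms: none
Why: Oxidative PMB cleavage (benzylic hydride abstraction, then hydrolysis of the oxocarbenium ion) in a buffered medium that leaves silyl ethers and alkenes untouched.

Step 19
Reactants: 32 (1R,3E,6E,8R,9S)-7-[(TBDPS-oxy)methyl]-8-[(TBS-oxy)methyl]-3-methyl-9-(6-methylhepta-1,5-dien-2-yl)cyclonona-3,6-dien-1-ol
Product: 33 (1R,3E,6E,8R,9R)-7-[(TBDPS-oxy)methyl]-8-[(TBS-oxy)methyl]-3-methyl-9-[(2S)-6-methylhept-5-en-2-yl]cyclonona-3,6-dien-1-ol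
Conditions: [Rh(nbd)(dppb)]BF4 (5 mol %), H2 (10 atm), CH2Cl2, rt
Reagents that add atoms: none
Why: Hydroxyl-directed homogeneous hydrogenation: the cationic rhodium binds the homoallylic C1 hydroxyl and the 1,1-disubstituted C10=C20 alkene. With C9–H eclipsing the methylene (least allylic strain), delivery from the C1 flank gives 10S. Trisubstituted alkenes react far more slowly with this catalyst, and the elevated pressure suppresses alkene migration.

Step 20
Reactants: 33 (1R,3E,6E,8R,9R)-7-[(TBDPS-oxy)methyl]-8-[(TBS-oxy)methyl]-3-methyl-9-[(2S)-6-methylhept-5-en-2-yl]cyclonona-3,6-dien-1-ol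
Product: 34 (1R,3E,6E,8R,9R)-7-[(TBDPS-oxy)methyl]-8-[(TBS-oxy)methyl]-3-methyl-9-[(2S)-6-methylhept-5-en-2-yl]cyclonona-3,6-dien-1-yl acetate
Conditions: Ac2O, pyridine, DMAP (cat.), CH2Cl2, 0 °C → rt
Reagents that add atoms: acetic anhydride, CC(=O)OC(C)=O
Why: DMAP-catalysed acylation of the secondary alcohol with retention at C1.

Step 21
Reactants: 34 (1R,3E,6E,8R,9R)-7-[(TBDPS-oxy)methyl]-8-[(TBS-oxy)methyl]-3-methyl-9-[(2S)-6-methylhept-5-en-2-yl]cyclonona-3,6-dien-1-yl acetate
Product: 35 (1R,3E,6E,8R,9R)-7,8-bis(hydroxymethyl)-3-methyl-9-[(2S)-6-methylhept-5-en-2-yl]cyclonona-3,6-dien-1-yl acetate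
Conditions: HF·pyridine, pyridine, THF, 0 °C → rt
Reagents that add atoms: none
Why: Buffered fluoride removes both primary silyl ethers. The acetate is stable and no base is present that could move it.

Step 22
Reactants: 35 (1R,3E,6E,8R,9R)-7,8-bis(hydroxymethyl)-3-methyl-9-[(2S)-6-methylhept-5-en-2-yl]cyclonona-3,6-dien-1-yl acetate
Product: 36 (1R,3E,6E,8R,9R)-7,8-diformyl-3-methyl-9-[(2S)-6-methylhept-5-en-2-yl]cyclonona-3,6-dien-1-yl acetate
Conditions: (COCl)2, DMSO, CH2Cl2, −78 °C; Et3N, −78 °C → −30 °C
Reagents that add atoms: none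
Why: Double Swern oxidation: both hydroxyls become alkoxysulfonium ions at −78 °C before base is added, so no hydroxy aldehyde and hence no lactol or lactone can form. Cold, brief contact with the amine protects the epimerisable C8.

## Compound list

1 | but-2-yne-1,4-diol | OCC#CCO | starting material
2 | 4-(TBS-oxy)but-2-yn-1-ol | OCC#CCO[Si](C)(C)C(C)(C)C | intermediate
3 | sodium alkenylaluminate from 2 (cyclic ate complex, formed in the flask) | [Na+].COCCO[Al-]1(OCCOC)OC/C=C\1CO[Si](C)(C)C(C)(C)C | intermediate
4 | (2Z)-4-(TBS-oxy)-3-iodobut-2-en-1-ol | OC/C=C(\I)CO[Si](C)(C)C(C)(C)C | intermediate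
5 | 5-bromo-2-methylpent-2-ene | CC(C)=CCCBr | starting material
6 | (4-methylpent-3-en-1-yl)zinc bromide (formed in the flask) | CC(C)=CCC[Zn]Br | intermediate
7 | (2E)-3-[(TBS-oxy)methyl]-7-methylocta-2,6-dien-1-ol | OC/C=C(\CCC=C(C)C)CO[Si](C)(C)C(C)(C)C | intermediate
8 | (2E)-3-[(TBS-oxy)methyl]-7-methylocta-2,6-dienal | O=C/C=C(\CCC=C(C)C)CO[Si](C)(C)C(C)(C)C | intermediate
9 | allenylboronic acid pinacol ester | C=C=CB1OC(C)(C)C(C)(C)O1 | starting material
10 | pinacol borate of 11 (formed in the flask) | C#CC[C@@H](OB1OC(C)(C)C(C)(C)O1)/C=C(\CCC=C(C)C)CO[Si](C)(C)C(C)(C)C | intermediate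
11 | (4R,5E)-6-[(TBS-oxy)methyl]-10-methylundeca-5,9-dien-1-yn-4-ol | C#CC[C@@H](O)/C=C(\CCC=C(C)C)CO[Si](C)(C)C(C)(C)C | intermediate
12 | (4R,5E)-6-[(TBS-oxy)methyl]-4-(PMB-oxy)-10-methylundeca-5,9-dien-1-yne | C#CC[C@@H](OCc1ccc(OC)cc1)/C=C(\CCC=C(C)C)CO[Si](C)(C)C(C)(C)C | intermediate
13 | 4-(TBDPS-oxy)but-2-yn-1-ol | OCC#CCO[Si](c1ccccc1)(c1ccccc1)C(C)(C)C | intermediate
14 | sodium alkenylaluminate from 13 (cyclic ate complex, formed in the flask) | [Na+].COCCO[Al-]1(OCCOC)OC/C=C\1CO[Si](c1ccccc1)(c1ccccc1)C(C)(C)C | intermediate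
15 | (2Z)-4-(TBDPS-oxy)-3-iodobut-2-en-1-ol | OC/C=C(\I)CO[Si](c1ccccc1)(c1ccccc1)C(C)(C)C | intermediate
16 | methyl bromoacetate | BrCC(=O)OC | starting material
17 | trimethylsilyl ether of 15 (formed in the flask) | C[Si](C)(C)OC/C=C(\I)CO[Si](c1ccccc1)(c1ccccc1)C(C)(C)C | intermediate
18 | (2-methoxy-2-oxoethyl)zinc bromide (formed in the flask) | Br[Zn]CC(=O)OC | intermediate
19 | trimethylsilyl ether of 20 (formed in the flask) | C[Si](C)(C)OC/C=C(\CC(=O)OC)CO[Si](c1ccccc1)(c1ccccc1)C(C)(C)C | intermediate
20 | methyl (3E)-3-[(TBDPS-oxy)methyl]-5-hydroxypent-3-enoate | OC/C=C(\CC(=O)OC)CO[Si](c1ccccc1)(c1ccccc1)C(C)(C)C | intermediate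
21 | methyl (3E)-5-chloro-3-[(TBDPS-oxy)methyl]pent-3-enoate | ClC/C=C(\CC(=O)OC)CO[Si](c1ccccc1)(c1ccccc1)C(C)(C)C | intermediate
22 | (E)-alkenyldimethylalane from 12 (formed in the flask) | C[Al](C)/C=C(\C)C[C@@H](OCc1ccc(OC)cc1)/C=C(\CCC=C(C)C)CO[Si](C)(C)C(C)(C)C | intermediate
23 | methyl (3E,6E,9R,10E)-11-[(TBS-oxy)methyl]-3-[(TBDPS-oxy)methyl]-9-(PMB-oxy)-7,15-dimethylhexadeca-3,6,10,14-tetraenoate | COC(=O)C/C(CO[Si](c1ccccc1)(c1ccccc1)C(C)(C)C)=C\C/C=C(\C)C[C@@H](OCc1ccc(OC)cc1)/C=C(\CCC=C(C)C)CO[Si](C)(C)C(C)(C)C | intermediate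
24 | methyl (3E,6E,9R,10E)-3-[(TBDPS-oxy)methyl]-11-(hydroxymethyl)-9-(PMB-oxy)-7,15-dimethylhexadeca-3,6,10,14-tetraenoate | COC(=O)C/C(CO[Si](c1ccccc1)(c1ccccc1)C(C)(C)C)=C\C/C=C(\C)C[C@@H](OCc1ccc(OC)cc1)/C=C(\CCC=C(C)C)CO | intermediate
25 | (3E,6E,9R,10E)-3-[(TBDPS-oxy)methyl]-11-(hydroxymethyl)-9-(PMB-oxy)-7,15-dimethylhexadeca-3,6,10,14-tetraenoic acid | OC(=O)C/C(CO[Si](c1ccccc1)(c1ccccc1)C(C)(C)C)=C\C/C=C(\C)C[C@@H](OCc1ccc(OC)cc1)/C=C(\CCC=C(C)C)CO | intermediate
26 | (4E,7E,10R,11E)-4-[(TBDPS-oxy)methyl]-10-(PMB-oxy)-8-methyl-12-(4-methylpent-3-en-1-yl)-1-oxacyclotrideca-4,7,11-trien-2-one | O=C1C/C(CO[Si](c2ccccc2)(c2ccccc2)C(C)(C)C)=C\C/C=C(C)/C[C@@H](OCc2ccc(OC)cc2)/C=C(\CCC=C(C)C)CO1 | intermediate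
27 | tert-butyldimethylsilyl ketene acetal of 26, C7 cis to the silyloxy group (formed in the flask) | CC(C)(C)[Si](C)(C)O/C1=C\C(CO[Si](c2ccccc2)(c2ccccc2)C(C)(C)C)=C/C/C=C(C)/C[C@@H](OCc2ccc(OC)cc2)/C=C(\CCC=C(C)C)CO1 | intermediate
28 | tert-butyldimethylsilyl ester of 29 (formed in the flask) | COc1ccc(cc1)CO[C@@H]2C/C(C)=C/C/C=C(/CO[Si](c3ccccc3)(c3ccccc3)C(C)(C)C)[C@H](C(=O)O[Si](C)(C)C(C)(C)C)[C@H]2C(=C)CCC=C(C)C | intermediate
29 | (1R,3E,6E,8R,9S)-7-[(TBDPS-oxy)methyl]-1-(PMB-oxy)-3-methyl-9-(6-methylhepta-1,5-dien-2-yl)cyclonona-3,6-diene-8-carboxylic acid | COc1ccc(cc1)CO[C@@H]2C/C(C)=C/C/C=C(/CO[Si](c3ccccc3)(c3ccccc3)C(C)(C)C)[C@H](C(O)=O)[C@H]2C(=C)CCC=C(C)C | intermediate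
30 | (1R,3E,6E,8R,9S)-8-(hydroxymethyl)-7-[(TBDPS-oxy)methyl]-1-(PMB-oxy)-3-methyl-9-(6-methylhepta-1,5-dien-2-yl)cyclonona-3,6-diene | COc1ccc(cc1)CO[C@@H]2C/C(C)=C/C/C=C(/CO[Si](c3ccccc3)(c3ccccc3)C(C)(C)C)[C@H](CO)[C@H]2C(=C)CCC=C(C)C | intermediate
31 | (1R,3E,6E,8R,9S)-8-[(TBS-oxy)methyl]-7-[(TBDPS-oxy)methyl]-1-(PMB-oxy)-3-methyl-9-(6-methylhepta-1,5-dien-2-yl)cyclonona-3,6-diene | COc1ccc(cc1)CO[C@@H]2C/C(C)=C/C/C=C(/CO[Si](c3ccccc3)(c3ccccc3)C(C)(C)C)[C@H](CO[Si](C)(C)C(C)(C)C)[C@H]2C(=C)CCC=C(C)C | intermediate
32 | (1R,3E,6E,8R,9S)-7-[(TBDPS-oxy)methyl]-8-[(TBS-oxy)methyl]-3-methyl-9-(6-methylhepta-1,5-dien-2-yl)cyclonona-3,6-dien-1-ol | O[C@@H]1C/C(C)=C/C/C=C(/CO[Si](c2ccccc2)(c2ccccc2)C(C)(C)C)[C@H](CO[Si](C)(C)C(C)(C)C)[C@H]1C(=C)CCC=C(C)C | intermediate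
33 | (1R,3E,6E,8R,9R)-7-[(TBDPS-oxy)methyl]-8-[(TBS-oxy)methyl]-3-methyl-9-[(2S)-6-methylhept-5-en-2-yl]cyclonona-3,6-dien-1-ol | O[C@@H]1C/C(C)=C/C/C=C(/CO[Si](c2ccccc2)(c2ccccc2)C(C)(C)C)[C@H](CO[Si](C)(C)C(C)(C)C)[C@H]1[C@@H](C)CCC=C(C)C | intermediate
34 | (1R,3E,6E,8R,9R)-7-[(TBDPS-oxy)methyl]-8-[(TBS-oxy)methyl]-3-methyl-9-[(2S)-6-methylhept-5-en-2-yl]cyclonona-3,6-dien-1-yl acetate | CC(=O)O[C@@H]1C/C(C)=C/C/C=C(/CO[Si](c2ccccc2)(c2ccccc2)C(C)(C)C)[C@H](CO[Si](C)(C)C(C)(C)C)[C@H]1[C@@H](C)CCC=C(C)C | intermediate
35 | (1R,3E,6E,8R,9R)-7,8-bis(hydroxymethyl)-3-methyl-9-[(2S)-6-methylhept-5-en-2-yl]cyclonona-3,6-dien-1-yl acetate | CC(=O)O[C@@H]1C/C(C)=C/C/C=C(/CO)[C@H](CO)[C@H]1[C@@H](C)CCC=C(C)C | intermediate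
36 | (1R,3E,6E,8R,9R)-7,8-diformyl-3-methyl-9-[(2S)-6-methylhept-5-en-2-yl]cyclonona-3,6-dien-1-yl acetate | CC(=O)O[C@@H]1C/C(C)=C/C/C=C(/C=O)[C@H](C=O)[C@H]1[C@@H](C)CCC=C(C)C | target

## Step count and least certain steps

Total: 22 steps. Longest linear sequence: 18 steps (steps 1–6, then 11–22); the branch through steps 7–10 is 16 steps long.

**Step 15 (key step).** The most likely failure is silylation of the enolate in the ring-cis geometry (C7 cis to the ring oxygen), which is the geometry small and medium lactones are forced into. Rearrangement through the cis-fused chair would then give the C8 epimer. Attack on the C9 face syn to the C1 ether is a second possibility, since the tether, not only allylic strain, decides the face. Fallback, from lactone 26: the rearrangement is run as in step 15, and if it delivers mainly the C8-epimeric acid F1, this is methylated with Me3SiCHN2 in MeOH–toluene to the C8-epimeric methyl ester F2. C8 is both α to the ester and allylic, so F2 is equilibrated with DBU in toluene to the trans methyl ester F3, where the ester and the C9 substituent avoid each other. LiAlH4 then gives alcohol 30, and the route continues at step 17.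

**Step 19.** Loss of facial control is the main risk, because rotation about C9–C10 is not fixed by the ring and the other rotamer would give the C10 epimer. Migration of the methylene at low hydrogen pressure and slow reduction of the strained C3=C4 alkene, also homoallylic to the C1 hydroxyl, are further risks. Fallback, from alcohol 30: the directing group is moved to the other flank of C10. With the C1 oxygen still a PMB ether, the free C19 hydroxyl of 30 directs [Rh(nbd)(dppb)]BF4 and hydrogen to give the C10-methyl alcohol F4. Silylation (TBSCl, imidazole) gives the silyl ether F5, and DDQ removes the PMB group to return to alcohol 33.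

**Step 14.** Intermolecular esterification to diolides, and SN2′ attack on or elimination of the allylic oxyphosphonium ion, can compete, because a chain with two E alkenes and one ring-cis alkene must fold into thirteen members. Fallback, from hydroxy acid 25: the acyl end is activated instead of the alkyl end. Shiina lactonisation with 2-methyl-6-nitrobenzoic anhydride and DMAP at room temperature and high dilution passes through the mixed anhydride F6 and closes to lactone 26 by attack of the C20 hydroxyl on C19. The temperature is kept low because the activated β,γ-unsaturated acid can isomerise.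

**Step 11.** In the one-pot sequence excess Me3Al meets the PMB ether and the ester. The π-allylpalladium intermediate can also lose the acidified C8 proton to give a dienoate instead of coupling. Fallback, from alkyne 12: carbometalation and coupling are separated. Carboalumination followed by iodine gives the (E)-alkenyl iodide F7, which is purified. Exchange with t-BuLi at −78 °C and ZnBr2 gives the alkenylzinc bromide F8, free of aluminium and zirconium, and this couples with chloride 21 under Pd(PPh3)4 to return to seco ester 23.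

**Step 22.** Epimerisation at C8 by the amine, or lactol and then lactone formation if one hydroxyl is oxidised before the other, would erode the last step. Fallback, from acetate 34: the two carbons are oxidised one after the other. PPTS in MeOH removes only the TBS ether to give the C19 alcohol F9, and Dess–Martin periodinane (NaHCO3) gives the C19 aldehyde F10. HF·pyridine then frees the C18 hydroxyl to give the hydroxy aldehyde F11, which may rest as its lactol. MnO2 oxidises only the allylic alcohol of the open form and not the saturated lactol, so the equilibrium drains to dialdehyde 36.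

## Further compounds

F1 | step 15 | (1R,3E,6E,8S,9S)-7-[(TBDPS-oxy)methyl]-1-(PMB-oxy)-3-methyl-9-(6-methylhepta-1,5-dien-2-yl)cyclonona-3,6-diene-8-carboxylic acid (C8 epimer of 29) | COc1ccc(cc1)CO[C@@H]2C/C(C)=C/C/C=C(/CO[Si](c3ccccc3)(c3ccccc3)C(C)(C)C)[C@@H](C(O)=O)[C@H]2C(=C)CCC=C(C)C
F2 | step 15 | methyl ester of F1 | COc1ccc(cc1)CO[C@@H]2C/C(C)=C/C/C=C(/CO[Si](c3ccccc3)(c3ccccc3)C(C)(C)C)[C@@H](C(=O)OC)[C@H]2C(=C)CCC=C(C)C
F3 | step 15 | methyl ester of 29 (C8 and C9 substituents trans) | COc1ccc(cc1)CO[C@@H]2C/C(C)=C/C/C=C(/CO[Si](c3ccccc3)(c3ccccc3)C(C)(C)C)[C@H](C(=O)OC)[C@H]2C(=C)CCC=C(C)C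
F4 | step 19 | (1R,3E,6E,8R,9R)-8-(hydroxymethyl)-7-[(TBDPS-oxy)methyl]-1-(PMB-oxy)-3-methyl-9-[(2S)-6-methylhept-5-en-2-yl]cyclonona-3,6-diene | COc1ccc(cc1)CO[C@@H]2C/C(C)=C/C/C=C(/CO[Si](c3ccccc3)(c3ccccc3)C(C)(C)C)[C@H](CO)[C@H]2[C@@H](C)CCC=C(C)C
F5 | step 19 | tert-butyldimethylsilyl ether of F4 | COc1ccc(cc1)CO[C@@H]2C/C(C)=C/C/C=C(/CO[Si](c3ccccc3)(c3ccccc3)C(C)(C)C)[C@H](CO[Si](C)(C)C(C)(C)C)[C@H]2[C@@H](C)CCC=C(C)C
F6 | step 14 | mixed anhydride of 25 with 2-methyl-6-nitrobenzoic acid | Cc1cccc([N+](=O)[O-])c1C(=O)OC(=O)C/C(CO[Si](c1ccccc1)(c1ccccc1)C(C)(C)C)=C\C/C=C(\C)C[C@@H](OCc1ccc(OC)cc1)/C=C(\CCC=C(C)C)CO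
F7 | step 11 | (1E,4R,5E)-6-[(TBS-oxy)methyl]-1-iodo-4-(PMB-oxy)-2,10-dimethylundeca-1,5,9-triene | I/C=C(\C)C[C@@H](OCc1ccc(OC)cc1)/C=C(\CCC=C(C)C)CO[Si](C)(C)C(C)(C)C
F8 | step 11 | alkenylzinc bromide from F7 | Br[Zn]/C=C(\C)C[C@@H](OCc1ccc(OC)cc1)/C=C(\CCC=C(C)C)CO[Si](C)(C)C(C)(C)C
F9 | step 22 | (1R,3E,6E,8R,9R)-8-(hydroxymethyl)-7-[(TBDPS-oxy)methyl]-3-methyl-9-[(2S)-6-methylhept-5-en-2-yl]cyclonona-3,6-dien-1-yl acetate | CC(=O)O[C@@H]1C/C(C)=C/C/C=C(/CO[Si](c2ccccc2)(c2ccccc2)C(C)(C)C)[C@H](CO)[C@H]1[C@@H](C)CCC=C(C)C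
F10 | step 22 | (1R,3E,6E,8R,9R)-8-formyl-7-[(TBDPS-oxy)methyl]-3-methyl-9-[(2S)-6-methylhept-5-en-2-yl]cyclonona-3,6-dien-1-yl acetate | CC(=O)O[C@@H]1C/C(C)=C/C/C=C(/CO[Si](c2ccccc2)(c2ccccc2)C(C)(C)C)[C@H](C=O)[C@H]1[C@@H](C)CCC=C(C)C
F11 | step 22 | (1R,3E,6E,8R,9R)-8-formyl-7-(hydroxymethyl)-3-methyl-9-[(2S)-6-methylhept-5-en-2-yl]cyclonona-3,6-dien-1-yl acetate | CC(=O)O[C@@H]1C/C(C)=C/C/C=C(/CO)[C@H](C=O)[C@H]1[C@@H](C)CCC=C(C)C
A1 | alternative 1 | nine-membered dienone (C8 ketone, ring-cis C6=C7, E C3=C4, C1 silyl ether) | CC(C)(C)[Si](C)(C)O[C@@H]1C/C(C)=C/C/C=C\C(=O)[C@H]1[C@@H](C)CCC=C(C)C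
A2 | alternative 2 | (E)-cyclononenone (C7 ketone, C1 PMB ether, C8 silyloxymethyl) | COc1ccc(cc1)CO[C@@H]2C/C(C)=C/CCC(=O)[C@H](CO[Si](C)(C)C(C)(C)C)[C@H]2[C@@H](C)CCC=C(C)C
A3 | alternative 3 | nine-membered homoallylic alcohol with C8 exocyclic methylene | O[C@@H]1C/C(C)=C/C/C=C(/CO[Si](C)(C)C(C)(C)C)C(=C)[C@H]1[C@@H](C)CCC=C(C)C
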